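## Structural features

The target (41) is a C20 xeniaphyllane-type diterpenoid monoacetate on a trans-fused bicyclo[7.2.0]undecane: a cyclobutane (C1, C9, C10, C11) shares the C1–C9 bond with a nine-membered carbocycle (C1–C9; caryophyllane numbering throughout, with 4-CH3, 8=CH2 and 11-CH3). The nine-membered ring carries a trans 4,5-epoxide (the oxide of an E-trisubstituted olefin) and an exocyclic methylidene at C8. The quaternary C11 carries, besides its methyl, C12 of a 3-hydroxy-3,6-dihydro-1,2-dioxine (C12 hemiketal, C13=C14, C15 bearing a methyl and an acetoxymethyl group, O–O between C15 and C12). Seven stereocentres are present, read from the SMILES as 1S, 4S, 5S, 9R, 11S, 12S, 15R. C9, C1 and C11 are contiguous on the four-membered ring (H1 and H9 trans, 11-CH3 cis to H9 and to the C1–C2 bond, the dioxine cis to H1), and C12/C15 are 1,4-related in the peroxide with the hemiketal OH cis to the 15-methyl. The bicyclic core has the configuration opposite to that of common (−)-caryophyllene oxide (1R,4R,5R,9S), so absolute configuration has to be made, not bought. Fragile elements are the O–O bond and peroxy hemiketal (reductants, phosphines, organometallics, hydrogenation catalysts), the epoxide and its strained olefin precursor (acid-triggered transannular cyclisation), the methylidene and the trans-fused cyclobutane. The real difficulties are the E-trisubstituted olefin inside a nine-membered ring, the quaternary C11 in a fixed relation to the ring fusion, and a late peroxide with a remote quaternary stereocentre. The key step uses C2–C3–C4–C5: with C2 and C5 bonded they form a cyclobutene cis-fused to a seven-membered ring (C1, C2, C5, C6, C7, C8, C9), and thermal cleavage of C2–C5 releases the nine-membered ring with C4=C5 E.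

## Logic of the disconnections

41 to 40. The two C–O bonds of the 4,5-epoxide are cut. The oxirane would not survive acid-catalysed perhydrolysis, so it is added last. The forward step must pick the endocyclic trisubstituted olefin over the methylidene and the dioxine olefin and attack its outer face.

40 to 39. The acetate C–O bond is cut. The forward step must acylate the primary alcohol and leave the tertiary hemiketal OH.

39 to 38. The two ring C–O bonds of the dioxine (O–C12 and O–C15) are cut. The peroxide then comes from H2O2 at the end, and ring, hemiketal and C15 reduce to one epoxide stereocentre plus a Z-enone. The forward step must open the epoxide at its tertiary allylic carbon with inversion and keep the enone Z.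

38 to 32 and 35 (through 37 and 36). After adjusting the C12 oxidation level and taking the Z-olefin back to an alkyne, the C12–C13 bond is cut. This gives a convergent union of a core aldehyde and a four-carbon epoxide. The forward sequence needs an organolithium addition before any peroxide exists and a semihydrogenation that touches only the alkyne.

35 to 33. The terminal alkyne carbon is removed (one-carbon homologation of an aldehyde). C15 is thereby traced to a commercial epoxy alcohol whose quaternary centre cannot epimerise.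

32 to 29 (through 31). The C12 oxidation level is adjusted and a carbonyl is put back at C2. That carbonyl is the residue of the ring expansion. The forward deoxygenation must not move C4=C5 or open the cyclobutane.

29 to 27 (through 28). A carboxyl is put back on C3 and silyl groups on both oxygens. The ketone becomes a masked β-keto ester. The forward steps must be neutral, which is why the ester is allyl.

27 to 26. The C2–C5 σ bond is re-formed. The strained E,Z-cyclononadiene becomes a cis-fused cyclobutene on a seven-membered ring, so the medium-ring problem reduces to a cycloheptanone enol ether. The forward opening must be conrotatory with the silyloxy group turning outward.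

26 to 22 and 25. The C4–C5 and C2–C3 bonds are cut ([2+2]). C3, C4, the 4-methyl and the ester come from an alkynoate. Regiochemistry follows from polarity (enol ether β-carbon C5 to alkynoate β-carbon C4), and cis fusion is enforced by ring size. 25 is cut at its ester C–O bond to 23 and 24.

22 to 21. The O–Si bond and one C6–H bond are cut (1,4-hydrosilylation of an enone). The enol ether is then regiospecific without base, which protects the C1 centre next to the carbonyl, since trans fusion on a seven-membered ring is expected to be the less stable. The forward step needs 1,4- over 1,2-addition and must spare the methylidene.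

21 to 20. The C5=C6 olefin is cut (ring-closing metathesis). The seven-membered ring becomes two arms on a trans-1,2-disubstituted cyclobutane. The forward step must close a strained ring faster than it oligomerises.

20 to 16 (through 19 and 18). The C8=CH2 bond (methylenation), the C7–C8 bond (allyl nucleophile on an amide) and the C2–C5 bond (vinyl nucleophile on an aldehyde) are cut. Both arms reduce to two carbonyls on the cyclobutane. The forward steps need an aldehyde that reacts before the amide and a non-basic methylenation.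

16 to 12 (through 14). The C2 aldehyde is traced to a styryl C=C, C1 is inverted, and the amide is exchanged for the directing anilide. The trans relation is thus traced to the all-cis product of a directed C–H functionalisation. The forward step needs only the aldehyde α-centre to epimerise.

12 to 10 and 11. The C1–C2 bond is cut (methylene C–H vinylation). C9, C1 and C11 then stem from one enantiotopic-group choice on an achiral cyclobutane. The forward step needs ligand control and a defined cis relation of amide and CH2OSi in 10.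

10 to 7 and 8 (through 9). The silyl O–Si and the amide C–N bonds are cut. The cis relation is traced to a bridged lactone.

7 to 1 and 3 (through 5, 4 and 2). The lactone C–O bond, one C–CO2Et bond, and the C9–C10 and C9–C1 ring bonds are cut. The cyclobutane comes from a malonate and a neopentyl dibromide made from 1. The forward lactonisation must funnel both C9 epimers into the one isomer that can close.

## Other disconnections considered

Alternative 1: The cut is the cyclobutane C9–C10 bond, through photochemical Wolff contraction of diazocyclopentanone A1 in methanol to cyclobutane ester A2.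
- Forward step: loss of N2, 1,2-shift of the ring CH2 to the carbene carbon with retention, and trapping of the ketene by methanol. C9 is then equilibrated trans to the side chain.
- In favour: the mechanism is well understood and stereospecific. The quaternary C11 can be set on a five-membered ring by conjugate-addition/alkylation logic. The C11 vinyl group is a direct aldehyde precursor, so no protecting group is needed at that carbon.
- Against: it solves only the four-membered ring. The E-olefin and the nine-membered ring still need a separate medium-ring closure with its own E/Z problem. A1 needs a quaternary centre that discriminates methyl from vinyl, a regioselective diazo transfer, and early use of the vinyl group before other olefins exist.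
- Comparison: on mechanistic certainty of the cyclobutane-forming event the alternative is the equal or the better of the C–H vinylation in step 7. On structure the chosen plan gets the cyclobutane from two bulk chemicals and lets one later step create ring size and olefin geometry together. On step economy the two are comparable up to the triad, but the alternative is longer overall.

Alternative 2: The cut is the two C–O bonds of the dioxine, from Z-enone epoxide A3 to dioxinol A4 with ethereal H2O2 and catalytic H3PMo12O40.
- In favour: both C–O bonds, the ring and C15 (by inversion) are made in one operation from H2O2, as late as possible. Nothing shorter is available for this ring.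
- Against: it is an end-game disconnection and says nothing about the carbocycle. A tertiary allylic centre can ionise, and the acid meets the strained diene.
- Comparison: the chosen plan uses this very closure as step 26 (A3 is 38, A4 is 39). On this bond set the alternative is the equal of the chosen plan, not a competitor. As the organising step of a whole route it would leave the E-cyclononene and the cyclobutane to some other method. The two disconnections are complementary.

Alternative 3: The cut is the C10–C11 and C1–C9 bonds, through cationic cyclisation of 12-silyloxyfarnesyl acetate A5 in a chiral confined Brønsted acid to A6.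
- Forward step: ionisation, 1,11-closure, 2,10-closure and loss of a methyl proton.
- In favour: the four- and nine-membered rings, the trans fusion, the E-olefin (carried over from the farnesyl 6,7-olefin) and the methylidene would all come in one step. The (E)-CH2OSi group of A5 maps onto the required C11 configuration if the olefin adds suprafacially. A5 is a few steps from farnesol, and A6 is the silyl ether of 31. On step economy the alternative is clearly the better, since it would replace steps 1–20.
- Against: anti-Markovnikov 1,11-closure to a secondary cation followed by cyclobutane formation has no counterpart outside enzymes. 1,6- and 1,10-closures, hydride shifts and further rearrangement of the acid-labile product compete. Enantio- and diastereocontrol rest on a catalyst that would have to be invented.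
- Comparison: on structure it is the most direct. On mechanism it is speculative where the chosen plan uses precedented reaction types throughout.

Key step: step 17

Remarks before the steps:
- Assumption on step 7: the sense of induction of the chiral ligand is not derived here; the ligand antipode that leads to 12 is meant.
- Remark on 26: the two new fusion centres (C2, C5) are written as one of the two possible cis-fused diastereomers. Both centres become sp2 in step 17, so either diastereomer leads to the same 27.
- Design of the key-step substrate: the enol ether is carried as the triisopropylsilyl ether, because a trimethylsilyl enol ether would be desilylated by the triflimide catalyst and give open-chain Michael products. The ester is carried as the allyl ester, because a simple alkyl ester would need hot halide or hydroxide, which the β,γ-unsaturated nine-membered keto ester is unlikely to tolerate.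
- The enol ether is made from an enone by 1,4-hydrosilylation rather than by deprotonating a ketone.

## Route

Step 1
Reactants: 1 1,1,1-tris(hydroxymethyl)ethane
Product: 2 3-bromo-2-(bromomethyl)-2-methylpropyl acetate
Conditions: HBr (33% in AcOH), AcOH, 110 °C, sealed vessel
Reagents that add atoms: hydrogen bromide, Br; acetic acid, CC(=O)O
Why: Acid-promoted substitution of two neopentyl hydroxyls with acetoxonium participation and Fischer esterification of the third, the usual entry to neopentyl dibromide monoacetates; no stereocentre.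

Step 2
Reactants: 2 3-bromo-2-(bromomethyl)-2-methylpropyl acetate; 3 diethyl malonate
Product: 4 diethyl 3-(acetoxymethyl)-3-methylcyclobutane-1,1-dicarboxylate
Conditions: NaH (2.2 equiv), diglyme, 0 → 130 °C
Reagents that add atoms: none
Why: Double malonate alkylation (Perkin cycloalkylation); the second, 4-exo-tet displacement is helped by the gem-disubstituent effect, and C9 is not yet stereogenic because it carries two identical esters.

Step 3
Reactants: 4 diethyl 3-(acetoxymethyl)-3-methylcyclobutane-1,1-dicarboxylate
Product: 5 ethyl 3-(acetoxymethyl)-3-methylcyclobutane-1-carboxylate (cis/trans mixture)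
Conditions: LiCl, H2O, DMSO, 150 °C
Reagents that add atoms: none
Why: Krapcho dealkoxycarbonylation of a geminal diester; the new C–H centre forms as a mixture that step 4 corrects, and material that loses its acetate converges there as well.

Step 4
Reactants: 5 ethyl 3-(acetoxymethyl)-3-methylcyclobutane-1-carboxylate
Product: 7 5-methyl-3-oxabicyclo[3.1.1]heptan-2-one, via ethyl 3-(hydroxymethyl)-3-methylcyclobutane-1-carboxylate 6 (not isolated)
Conditions: NaOEt (0.3 equiv), EtOH, 60 °C; then KOtBu (0.2 equiv), toluene, reflux with continuous removal of EtOH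
Reagents that add atoms: none
Why: Base-mediated epimerising lactonisation: transesterification frees the hydroxyl, the ester α-centre equilibrates through its enolate and only the cis isomer can close. The bridged lactone cannot enolise at its bridgehead and is the sink, which fixes the cis relation of the acyl carbon and the CH2O group.

Step 5
Reactants: 7 5-methyl-3-oxabicyclo[3.1.1]heptan-2-one; 8 2,3,5,6-tetrafluoro-4-(trifluoromethyl)aniline
Product: 9 cis-3-(hydroxymethyl)-3-methyl-N-[2,3,5,6-tetrafluoro-4-(trifluoromethyl)phenyl]cyclobutane-1-carboxamide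
Conditions: AlMe3 (1.2 equiv), toluene, 0 → 80 °C
Reagents that add atoms: none
Why: Weinreb-type aminolysis of the strained lactone by the dimethylaluminium anilide; the lactone bridge becomes the cis-1,3 relation of amide and hydroxymethyl, and no stereocentre is touched.

Step 6
Reactants: 9 cis-3-(hydroxymethyl)-3-methyl-N-[2,3,5,6-tetrafluoro-4-(trifluoromethyl)phenyl]cyclobutane-1-carboxamide
Product: 10 cis-3-[(tert-butyldiphenylsilyloxy)methyl]-3-methyl-N-[2,3,5,6-tetrafluoro-4-(trifluoromethyl)phenyl]cyclobutane-1-carboxamide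
Conditions: TBDPSCl, imidazole, DMF, 23 °C
Reagents that add atoms: tert-butyl(chloro)diphenylsilane, CC(C)(C)[Si](Cl)(c1ccccc1)c1ccccc1
Why: Standard silylation of the primary neopentyl alcohol; the electron-poor anilide N–H is not silylated under these conditions.

Step 7
Reactants: 10 cis-3-[(tert-butyldiphenylsilyloxy)methyl]-3-methyl-N-[2,3,5,6-tetrafluoro-4-(trifluoromethyl)phenyl]cyclobutane-1-carboxamide; 11 (E)-(2-iodovinyl)benzene
Product: 12 (1R,2R,3S)-3-[(tert-butyldiphenylsilyloxy)methyl]-3-methyl-2-[(E)-2-phenylvinyl]-N-[2,3,5,6-tetrafluoro-4-(trifluoromethyl)phenyl]cyclobutane-1-carboxamide (amide, styryl and CH2OSi all cis)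
Conditions: Pd(OAc)2 (10 mol%), chiral N-acetyl aminomethyl-oxazoline ligand (20 mol%), Ag2CO3 (1.5 equiv), (CF3)2CHOH, 80 °C
Reagents that add atoms: none
Why: Ligand-controlled enantioselective β-methylene C–H vinylation of an N-(polyfluoroaryl) cyclobutanecarboxamide with a vinyl iodide (five-membered palladacycle, divalent/tetravalent palladium cycle). The substituent is delivered cis to the amide and the ligand picks one of the two enantiotopic CH2 groups, so the three stereocentres of the cyclobutane follow from that single choice and from the cis relation built in step 4.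

Step 8
Reactants: 12 (1R,2R,3S)-3-[(tert-butyldiphenylsilyloxy)methyl]-3-methyl-2-[(E)-2-phenylvinyl]-N-[2,3,5,6-tetrafluoro-4-(trifluoromethyl)phenyl]cyclobutane-1-carboxamide
Product: 14 (1R,2R,3S)-3-[(tert-butyldiphenylsilyloxy)methyl]-N-methoxy-N,3-dimethyl-2-[(E)-2-phenylvinyl]cyclobutane-1-carboxamide, via N-Boc anilide 13 (not isolated)
Conditions: Boc2O, DMAP (0.2 equiv), MeCN, 23 °C; then MeNHOMe·HCl, Et3N, 40 °C
Reagents that add atoms: N,O-dimethylhydroxylamine hydrochloride, CNOC.Cl
Why: N-Boc activation turns the anilide into a twisted N-acyl carbamate whose acyl carbonyl undergoes amine substitution (transamidation), releasing the auxiliary as its carbamate; the weakly basic medium should leave the cis amide α-centre alone.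

Step 9
Reactants: 14 (1R,2R,3S)-3-[(tert-butyldiphenylsilyloxy)methyl]-N-methoxy-N,3-dimethyl-2-[(E)-2-phenylvinyl]cyclobutane-1-carboxamide
Product: 16 (1R,2S,3S)-3-[(tert-butyldiphenylsilyloxy)methyl]-2-formyl-N-methoxy-N,3-dimethylcyclobutane-1-carboxamide (formyl trans to the amide and to CH2OSi, cis to the 3-methyl), via cis aldehyde 15 (not isolated)
Conditions: O3, CH2Cl2/MeOH, −78 °C; Me2S; then DBU (0.2 equiv), CH2Cl2, 23 °C
Reagents that add atoms: ozone, [O-][O+]=O
Why: Ozonolysis unveils the C2 aldehyde. DBU epimerises only the aldehyde α-carbon (C1 of the target), and the crowded all-cis isomer should relax to the isomer with CHO trans to both larger neighbours (thermodynamic control), which is the trans relation of the later ring fusion.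

Step 10
Reactants: 16 (1R,2S,3S)-3-[(tert-butyldiphenylsilyloxy)methyl]-2-formyl-N-methoxy-N,3-dimethylcyclobutane-1-carboxamide
Product: 18 1-[(1R,2S,3S)-3-[(tert-butyldiphenylsilyloxy)methyl]-2-(1-hydroxyprop-2-en-1-yl)-3-methylcyclobutyl]but-3-en-1-one (carbinol epimers), via hydroxy Weinreb amide 17 (not isolated)
Conditions: CH2=CHMgBr (1.1 equiv), THF, −78 °C; then CH2=CHCH2MgBr (2.5 equiv), −78 → 0 °C; aq. NH4Cl, 0 °C
Reagents that add atoms: vinylmagnesium bromide, C=C[Mg]Br; allylmagnesium bromide, C=CC[Mg]Br
Why: Grignard addition to the aldehyde, which reacts well before the amide at −78 °C, then Weinreb ketone synthesis through the chelated tetrahedral intermediate; the carbinol centre forms as epimers and is erased in step 12.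

Step 11
Reactants: 18 1-[(1R,2S,3S)-3-[(tert-butyldiphenylsilyloxy)methyl]-2-(1-hydroxyprop-2-en-1-yl)-3-methylcyclobutyl]but-3-en-1-one
Product: 19 1-[(1S,2R,4S)-4-[(tert-butyldiphenylsilyloxy)methyl]-4-methyl-2-(penta-1,4-dien-2-yl)cyclobutyl]prop-2-en-1-ol (carbinol epimers)
Conditions: Zn, CH2Br2, TiCl4, THF/CH2Cl2, 0 → 23 °C
Reagents that add atoms: dibromomethane, BrCBr
Why: Takai–Lombardo methylenation; the non-basic gem-dimetallic reagent olefinates enolisable β,γ-unsaturated ketones without conjugation and tolerates a free hydroxyl; no stereocentre is formed.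

Step 12
Reactants: 19 1-[(1S,2R,4S)-4-[(tert-butyldiphenylsilyloxy)methyl]-4-methyl-2-(penta-1,4-dien-2-yl)cyclobutyl]prop-2-en-1-ol
Product: 20 1-[(1S,2R,4S)-4-[(tert-butyldiphenylsilyloxy)methyl]-4-methyl-2-(penta-1,4-dien-2-yl)cyclobutyl]prop-2-en-1-one
Conditions: Dess–Martin periodinane, NaHCO3, CH2Cl2, 0 °C
Reagents that add atoms: none
Why: Dess–Martin oxidation of the secondary allylic alcohol under buffered conditions that spare the skipped diene; both carbinol epimers converge.

Step 13
Reactants: 20 1-[(1S,2R,4S)-4-[(tert-butyldiphenylsilyloxy)methyl]-4-methyl-2-(penta-1,4-dien-2-yl)cyclobutyl]prop-2-en-1-one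
Product: 21 (1S,7R,9S)-9-[(tert-butyldiphenylsilyloxy)methyl]-9-methyl-6-methylidenebicyclo[5.2.0]non-3-en-2-one (trans-fused)
Conditions: second-generation Grubbs catalyst RuCl2(=CHPh)(PCy3)(H2IMes) (5 mol%), 1,4-benzoquinone (10 mol%), CH2Cl2 (2 mM), 40 °C
Reagents that add atoms: none
Why: Ring-closing metathesis between the monosubstituted olefin (initiation site) and the vinyl ketone, with the 1,1-disubstituted olefin as spectator, gives the seven-membered cis-enone. The trans ring fusion set in step 9 is kept because nothing enolises towards C1.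

Step 14
Reactants: 21 (1S,7R,9S)-9-[(tert-butyldiphenylsilyloxy)methyl]-9-methyl-6-methylidenebicyclo[5.2.0]non-3-en-2-one
Product: 22 (1S,7R,9S)-9-[(tert-butyldiphenylsilyloxy)methyl]-9-methyl-6-methylidene-2-(triisopropylsilyloxy)bicyclo[5.2.0]non-2-ene
Conditions: i-Pr3SiH, Pt2[(CH2=CHSiMe2)2O]3 (1 mol%), toluene, 60 °C
Reagents that add atoms: triisopropylsilane, CC(C)[SiH](C(C)C)C(C)C
Why: Platinum-catalysed 1,4-hydrosilylation of the enone gives the silyl enol ether regiospecifically at C2=C5 (caryophyllane numbering) without base, so the epimerisable centre next to the carbonyl is never enolised; the hindered trialkylsilane should not add to the 1,1-disubstituted olefin.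

Step 15
Reactants: 23 but-2-ynoic acid; 24 allyl bromide
Product: 25 allyl but-2-ynoate
Conditions: K2CO3, DMF, 0 → 23 °C
Reagents that add atoms: none
Why: O-Alkylation of the carboxylate (SN2 at the allylic bromide).

Step 16
Reactants: 22 (1S,7R,9S)-9-[(tert-butyldiphenylsilyloxy)methyl]-9-methyl-6-methylidene-2-(triisopropylsilyloxy)bicyclo[5.2.0]non-2-ene; 25 allyl butynoate (allyl but-2-ynoate)
Product: 26 allyl 11-[(tert-butyldiphenylsilyloxy)methyl]-4,11-dimethyl-8-methylidene-2-(triisopropylsilyloxy)tricyclo[7.2.0.0(2,5)]undec-3-ene-3-carboxylate (cyclobutene cis-fused at C2/C5, cyclobutane trans-fused at C1/C9)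
Conditions: HNTf2 (3 mol%), CH2Cl2, −78 → −40 °C; Et3N quench
Reagents that add atoms: none
Why: Silyl triflimide formed in situ catalyses a stepwise [2+2]: Mukaiyama–Michael attack of C5 on the β-carbon of the ynoate (C4), then closure of the allenoate carbon C3 on the silyloxocarbenium C2. The four-membered ring can only be cis-fused, and the bulky silyl group disfavours desilylative open-chain products.

Step 17
Reactants: 26 allyl 11-[(tert-butyldiphenylsilyloxy)methyl]-4,11-dimethyl-8-methylidene-2-(triisopropylsilyloxy)tricyclo[7.2.0.0(2,5)]undec-3-ene-3-carboxylate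
Product: 27 allyl (1S,2Z,4E,9R,11S)-11-[(tert-butyldiphenylsilyloxy)methyl]-4,11-dimethyl-8-methylidene-2-(triisopropylsilyloxy)bicyclo[7.2.0]undeca-2,4-diene-3-carboxylate
Conditions: toluene (0.02 M), 2,6-lutidine (5 mol%), 70 °C
Reagents that add atoms: none
Why: Thermal conrotatory 4π-electrocyclic ring opening of the cyclobutene: the C2–C5 σ bond shared by the four- and seven-membered rings breaks and no σ bond forms; the closest known reaction type is the opening of 1-silyloxybicyclo[n.2.0]alkene carboxylates to cis,trans-cycloalkadienes used as a two-carbon ring expansion. The nine-membered ring is not closed by bond formation but arises when the two rings merge on cleavage of their common bond, so no cyclisation mode applies. No stereocentre is created and two (C2, C5) are cleared; the new stereo-element is the C4=C5 geometry. In a conrotation one substituent on each breaking-bond carbon turns outward and one inward; the oxygen donor on C2 strongly prefers the outward path, which sends C1 inward, and because the fusion is cis the same rotation sends C6 outward and H5 inward, giving C4=C5 E in the ring and the enol ether C2=C3 Z. The 4-methyl sits on the sp2 carbon C4 and does not rotate, so the only group forced inward at C5 is hydrogen. Cyclobutene strain and the push–pull conjugation of the β-silyloxy acrylate pay for the strain of the E-cyclononene. The step needs the donor-outward mode over the reverse conrotation (secured electronically and sterically as above) and a temperature low enough to avoid hydrogen shifts or E-to-Z isomerisation, while the trace of base keeps the silyl dienol ether from acid-induced cleavage. Both possible ring-fusion diastereomers of 26 should give the same 27, whose ring conformers interconvert.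

Step 18
Reactants: 27 allyl (1S,2Z,4E,9R,11S)-11-[(tert-butyldiphenylsilyloxy)methyl]-4,11-dimethyl-8-methylidene-2-(triisopropylsilyloxy)bicyclo[7.2.0]undeca-2,4-diene-3-carboxylate
Product: 28 allyl (1S,4E,9R,11S)-11-(hydroxymethyl)-4,11-dimethyl-8-methylidene-2-oxobicyclo[7.2.0]undec-4-ene-3-carboxylate (C3 epimers and enol)
Conditions: TBAF (4 equiv), AcOH (4 equiv), THF, 0 → 35 °C
Reagents that add atoms: none
Why: Buffered fluoride cleaves the silyl dienol ether to the β-keto ester and, more slowly, the neopentyl silyl ether. The near-neutral medium and the stabilised, largely enolised β-keto ester should prevent migration of C4=C5; C3 is a labile centre of no consequence.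

Step 19
Reactants: 28 allyl (1S,4E,9R,11S)-11-(hydroxymethyl)-4,11-dimethyl-8-methylidene-2-oxobicyclo[7.2.0]undec-4-ene-3-carboxylate
Product: 29 (1S,4E,9R,11S)-11-(hydroxymethyl)-4,11-dimethyl-8-methylidenebicyclo[7.2.0]undec-4-en-2-one
Conditions: Pd(PPh3)4 (5 mol%), morpholine (5 equiv), THF, 23 °C
Reagents that add atoms: none
Why: Tsuji-type deallylation (capture of the π-allyl by morpholine) gives the β-keto acid, which decarboxylates at room temperature; the enol is protonated at C3, and trans fusion at C1 is expected to be the stable arrangement on the nine-membered ring.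

Step 20
Reactants: 29 (1S,4E,9R,11S)-11-(hydroxymethyl)-4,11-dimethyl-8-methylidenebicyclo[7.2.0]undec-4-en-2-one
Product: 31 [(1S,4E,9R,11S)-4,11-dimethyl-8-methylidenebicyclo[7.2.0]undec-4-en-11-yl]methanol, via tosylhydrazone 30 (not isolated)
Conditions: TsNHNH2, EtOH, 50 °C; evaporate; catecholborane (3 equiv), CHCl3, 0 °C; then NaOAc·3H2O, 60 °C
Reagents that add atoms: none
Why: Tosylhydrazone formation, hydride delivery to C=N, acetate-induced loss of sulfinate and extrusion of N2 from the diazene (a mild Wolff–Kishner-type deoxygenation). With a non-conjugated hydrazone the hydrogen arrives at the former carbonyl carbon, so the β,γ-olefin should stay in place; no stereocentre is formed.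

Step 21
Reactants: 31 [(1S,4E,9R,11S)-4,11-dimethyl-8-methylidenebicyclo[7.2.0]undec-4-en-11-yl]methanol
Product: 32 (1S,4E,9R,11S)-4,11-dimethyl-8-methylidenebicyclo[7.2.0]undec-4-ene-11-carbaldehyde
Conditions: Dess–Martin periodinane, NaHCO3, CH2Cl2, 0 °C
Reagents that add atoms: none
Why: Dess–Martin oxidation of the neopentyl primary alcohol; the aldehyde has no α-hydrogen and cannot epimerise.

Step 22
Reactants: 33 (S)-(2-methyloxiran-2-yl)methanol
Product: 35 (S)-2-ethynyl-2-methyloxirane, via (R)-2-methyloxirane-2-carbaldehyde 34 (not isolated)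
Conditions: Dess–Martin periodinane, NaHCO3, CH2Cl2, 0 °C; filter; then dimethyl (1-diazo-2-oxopropyl)phosphonate, K2CO3, MeOH, 0 → 23 °C; used as a THF solution
Reagents that add atoms: dimethyl (1-diazo-2-oxopropyl)phosphonate, COP(=O)(OC)C(=[N+]=[N-])C(C)=O
Why: Oxidation followed by Ohira–Bestmann (Seyferth–Gilbert) homologation; the quaternary epoxide carbon has no α-hydrogen, so its configuration is carried through unchanged.

Step 23
Reactants: 32 (1S,4E,9R,11S)-4,11-dimethyl-8-methylidenebicyclo[7.2.0]undec-4-ene-11-carbaldehyde; 35 (S)-2-ethynyl-2-methyloxirane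
Product: 36 1-[(1S,4E,9R,11S)-4,11-dimethyl-8-methylidenebicyclo[7.2.0]undec-4-en-11-yl]-3-[(2S)-2-methyloxiran-2-yl]prop-2-yn-1-ol (carbinol epimers)
Conditions: 35, n-BuLi, THF, −78 °C; then 32, −78 → −40 °C; aq. NH4Cl
Reagents that add atoms: none
Why: 1,2-Addition of the lithium acetylide to the hindered, non-enolisable aldehyde at low temperature, where the propargylic epoxide is stable; the carbinol epimers converge in step 25.

Step 24
Reactants: 36 1-[(1S,4E,9R,11S)-4,11-dimethyl-8-methylidenebicyclo[7.2.0]undec-4-en-11-yl]-3-[(2S)-2-methyloxiran-2-yl]prop-2-yn-1-ol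
Product: 37 (2Z)-1-[(1S,4E,9R,11S)-4,11-dimethyl-8-methylidenebicyclo[7.2.0]undec-4-en-11-yl]-3-[(2S)-2-methyloxiran-2-yl]prop-2-en-1-ol (carbinol epimers)
Conditions: H2 (1 atm), Pd/CaCO3 poisoned with Pb(OAc)2 (Lindlar catalyst), quinoline, EtOAc, 23 °C, stopped after 1 equiv H2
Reagents that add atoms: none
Why: Lindlar semihydrogenation delivers H2 syn and gives the Z-olefin; the poisoned catalyst should discriminate the alkyne from the methylidene and the trisubstituted ring olefin.

Step 25
Reactants: 37 (2Z)-1-[(1S,4E,9R,11S)-4,11-dimethyl-8-methylidenebicyclo[7.2.0]undec-4-en-11-yl]-3-[(2S)-2-methyloxiran-2-yl]prop-2-en-1-ol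
Product: 38 (2Z)-1-[(1S,4E,9R,11S)-4,11-dimethyl-8-methylidenebicyclo[7.2.0]undec-4-en-11-yl]-3-[(2S)-2-methyloxiran-2-yl]prop-2-en-1-one
Conditions: Dess–Martin periodinane, pyridine, CH2Cl2, 0 °C, exclusion of light
Reagents that add atoms: none
Why: Buffered Dess–Martin oxidation of the Z-allylic alcohol without the acid, base or light that would isomerise the Z-enone; both carbinol epimers give the same ketone.

Step 26
Reactants: 38 (2Z)-1-[(1S,4E,9R,11S)-4,11-dimethyl-8-methylidenebicyclo[7.2.0]undec-4-en-11-yl]-3-[(2S)-2-methyloxiran-2-yl]prop-2-en-1-one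
Product: 39 (3S,6R)-3-[(1S,4E,9R,11S)-4,11-dimethyl-8-methylidenebicyclo[7.2.0]undec-4-en-11-yl]-6-(hydroxymethyl)-6-methyl-3,6-dihydro-1,2-dioxin-3-ol
Conditions: H2O2 (anhydrous, in Et2O, 5 equiv), H3PMo12O40 (3 mol%), Et2O, 0 → 23 °C
Reagents that add atoms: hydrogen peroxide, OO
Why: Phosphomolybdic-acid-catalysed perhydrolysis of the 2,2-disubstituted epoxide at its tertiary allylic carbon with inversion, combined with closure of the γ-hydroperoxy Z-enone to the six-membered peroxy hemiketal (the two events may occur in either order). C15 (R) comes from the (S)-epoxide by inversion, and C12 should settle by ring–chain equilibration on the epimer with a pseudo-axial anomeric OH and a pseudo-equatorial cyclobutyl group.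

Step 27
Reactants: 39 (3S,6R)-3-[(1S,4E,9R,11S)-4,11-dimethyl-8-methylidenebicyclo[7.2.0]undec-4-en-11-yl]-6-(hydroxymethyl)-6-methyl-3,6-dihydro-1,2-dioxin-3-ol
Product: 40 [(3R,6S)-6-[(1S,4E,9R,11S)-4,11-dimethyl-8-methylidenebicyclo[7.2.0]undec-4-en-11-yl]-6-hydroxy-3-methyl-3,6-dihydro-1,2-dioxin-3-yl]methyl acetate
Conditions: Ac2O (1.2 equiv), pyridine, CH2Cl2, 0 °C
Reagents that add atoms: acetic anhydride, CC(=O)OC(C)=O
Why: Acylation of the primary alcohol; the tertiary hemiketal OH is far less nucleophilic, and both peroxide-bearing carbons are quaternary, so base-induced Kornblum–DeLaMare cleavage is not possible.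

Step 28
Reactants: 40 [(3R,6S)-6-[(1S,4E,9R,11S)-4,11-dimethyl-8-methylidenebicyclo[7.2.0]undec-4-en-11-yl]-6-hydroxy-3-methyl-3,6-dihydro-1,2-dioxin-3-yl]methyl acetate
Product: 41 [(3R,6S)-6-[(1S,4S,5S,9R,11S)-4,5-epoxy-4,11-dimethyl-8-methylidenebicyclo[7.2.0]undecan-11-yl]-6-hydroxy-3-methyl-3,6-dihydro-1,2-dioxin-3-yl]methyl acetate (CNP0169860.2)
Conditions: m-CPBA (1.05 equiv), NaHCO3, CH2Cl2, −20 → 0 °C
Reagents that add atoms: 3-chloroperoxybenzoic acid, OOC(=O)c1cccc(Cl)c1
Why: Prilezhaev epoxidation: the strained, electron-rich trisubstituted ring olefin should react well before the methylidene or the dioxine olefin flanked by two oxygenated carbons. Attack on the exposed outer face of the E-olefin, as in the conversion of caryophyllene to its oxide, sets C4 (S) and C5 (S) together by syn addition.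

## Compound list

1 | 1,1,1-tris(hydroxymethyl)ethane | CC(CO)(CO)CO | starting material
2 | 3-bromo-2-(bromomethyl)-2-methylpropyl acetate | CC(=O)OCC(C)(CBr)CBr | intermediate
3 | diethyl malonate | CCOC(=O)CC(=O)OCC | starting material
4 | diethyl 3-(acetoxymethyl)-3-methylcyclobutane-1,1-dicarboxylate | CCOC(=O)C1(C(=O)OCC)CC(C)(COC(C)=O)C1 | intermediate
5 | ethyl 3-(acetoxymethyl)-3-methylcyclobutane-1-carboxylate (cis/trans mixture, no descriptor) | CCOC(=O)C1CC(C)(COC(C)=O)C1 | intermediate
6 | ethyl 3-(hydroxymethyl)-3-methylcyclobutane-1-carboxylate (equilibrating cis/trans mixture) | CCOC(=O)C1CC(C)(CO)C1 | intermediate (not isolated)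
7 | 5-methyl-3-oxabicyclo[3.1.1]heptan-2-one (achiral bridged lactone) | O=C1OCC2(C)CC1C2 | intermediate
8 | 2,3,5,6-tetrafluoro-4-(trifluoromethyl)aniline | Nc1c(F)c(F)c(C(F)(F)F)c(F)c1F | starting material
9 | cis-3-(hydroxymethyl)-3-methyl-N-[2,3,5,6-tetrafluoro-4-(trifluoromethyl)phenyl]cyclobutane-1-carboxamide (achiral) | C1[C@H](C(=O)Nc2c(F)c(F)c(C(F)(F)F)c(F)c2F)C[C@]1(C)CO | intermediate
10 | cis-3-[(tert-butyldiphenylsilyloxy)methyl]-3-methyl-N-[2,3,5,6-tetrafluoro-4-(trifluoromethyl)phenyl]cyclobutane-1-carboxamide (achiral) | C1[C@H](C(=O)Nc2c(F)c(F)c(C(F)(F)F)c(F)c2F)C[C@]1(C)CO[Si](c3ccccc3)(c4ccccc4)C(C)(C)C | intermediate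
11 | (E)-(2-iodovinyl)benzene | I/C=C/c1ccccc1 | starting material
12 | (1R,2R,3S)-3-[(tert-butyldiphenylsilyloxy)methyl]-3-methyl-2-[(E)-2-phenylvinyl]-N-[2,3,5,6-tetrafluoro-4-(trifluoromethyl)phenyl]cyclobutane-1-carboxamide | c5ccccc5/C=C/[C@@H]1[C@H](C(=O)Nc2c(F)c(F)c(C(F)(F)F)c(F)c2F)C[C@]1(C)CO[Si](c3ccccc3)(c4ccccc4)C(C)(C)C | intermediate
13 | N-Boc anilide of 12 | c5ccccc5/C=C/[C@@H]1[C@H](C(=O)N(C(=O)OC(C)(C)C)c2c(F)c(F)c(C(F)(F)F)c(F)c2F)C[C@]1(C)CO[Si](c3ccccc3)(c4ccccc4)C(C)(C)C | intermediate (not isolated)
14 | (1R,2R,3S)-3-[(tert-butyldiphenylsilyloxy)methyl]-N-methoxy-N,3-dimethyl-2-[(E)-2-phenylvinyl]cyclobutane-1-carboxamide | c5ccccc5/C=C/[C@@H]1[C@H](C(=O)N(C)OC)C[C@]1(C)CO[Si](c3ccccc3)(c4ccccc4)C(C)(C)C | intermediate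
15 | (1R,2R,3S)-3-[(tert-butyldiphenylsilyloxy)methyl]-2-formyl-N-methoxy-N,3-dimethylcyclobutane-1-carboxamide (all-cis) | O=C[C@@H]1[C@H](C(=O)N(C)OC)C[C@]1(C)CO[Si](c3ccccc3)(c4ccccc4)C(C)(C)C | intermediate (not isolated)
16 | (1R,2S,3S)-3-[(tert-butyldiphenylsilyloxy)methyl]-2-formyl-N-methoxy-N,3-dimethylcyclobutane-1-carboxamide (formyl trans to amide) | O=C[C@H]1[C@H](C(=O)N(C)OC)C[C@]1(C)CO[Si](c3ccccc3)(c4ccccc4)C(C)(C)C | intermediate
17 | (1R,2S,3S)-3-[(tert-butyldiphenylsilyloxy)methyl]-2-(1-hydroxyprop-2-en-1-yl)-N-methoxy-N,3-dimethylcyclobutane-1-carboxamide (carbinol epimers; formed as its magnesium alkoxide) | C=CC(O)[C@H]1[C@H](C(=O)N(C)OC)C[C@]1(C)CO[Si](c3ccccc3)(c4ccccc4)C(C)(C)C | intermediate (not isolated)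
18 | 1-[(1R,2S,3S)-3-[(tert-butyldiphenylsilyloxy)methyl]-2-(1-hydroxyprop-2-en-1-yl)-3-methylcyclobutyl]but-3-en-1-one (carbinol epimers) | C=CC(O)[C@H]1[C@H](C(=O)CC=C)C[C@]1(C)CO[Si](c3ccccc3)(c4ccccc4)C(C)(C)C | intermediate
19 | 1-[(1S,2R,4S)-4-[(tert-butyldiphenylsilyloxy)methyl]-4-methyl-2-(penta-1,4-dien-2-yl)cyclobutyl]prop-2-en-1-ol (carbinol epimers) | C=CC(O)[C@H]1[C@H](C(=C)CC=C)C[C@]1(C)CO[Si](c3ccccc3)(c4ccccc4)C(C)(C)C | intermediate
20 | 1-[(1S,2R,4S)-4-[(tert-butyldiphenylsilyloxy)methyl]-4-methyl-2-(penta-1,4-dien-2-yl)cyclobutyl]prop-2-en-1-one | C=CC(=O)[C@H]1[C@H](C(=C)CC=C)C[C@]1(C)CO[Si](c3ccccc3)(c4ccccc4)C(C)(C)C | intermediate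
21 | (1S,7R,9S)-9-[(tert-butyldiphenylsilyloxy)methyl]-9-methyl-6-methylidenebicyclo[5.2.0]non-3-en-2-one | C=C1C/C=C\C(=O)[C@H]2[C@H]1C[C@]2(C)CO[Si](c3ccccc3)(c4ccccc4)C(C)(C)C | intermediate
22 | (1S,7R,9S)-9-[(tert-butyldiphenylsilyloxy)methyl]-9-methyl-6-methylidene-2-(triisopropylsilyloxy)bicyclo[5.2.0]non-2-ene | C=C1CC/C=C(O[Si](C(C)C)(C(C)C)C(C)C)\[C@H]2[C@H]1C[C@]2(C)CO[Si](c3ccccc3)(c4ccccc4)C(C)(C)C | intermediate
23 | but-2-ynoic acid | CC#CC(=O)O | starting material
24 | allyl bromide | C=CCBr | starting material
25 | allyl but-2-ynoate | CC#CC(=O)OCC=C | intermediate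
26 | allyl 11-[(tert-butyldiphenylsilyloxy)methyl]-4,11-dimethyl-8-methylidene-2-(triisopropylsilyloxy)tricyclo[7.2.0.0(2,5)]undec-3-ene-3-carboxylate (cis at C2/C5, trans at C1/C9) | C=C1CC[C@@H]2C(C)=C(C(=O)OCC=C)[C@]2(O[Si](C(C)C)(C(C)C)C(C)C)[C@H]2[C@H]1C[C@]2(C)CO[Si](c3ccccc3)(c4ccccc4)C(C)(C)C | intermediate
27 | allyl (1S,2Z,4E,9R,11S)-11-[(tert-butyldiphenylsilyloxy)methyl]-4,11-dimethyl-8-methylidene-2-(triisopropylsilyloxy)bicyclo[7.2.0]undeca-2,4-diene-3-carboxylate | C=C1CC/C=C(C)/C(C(=O)OCC=C)=C(O[Si](C(C)C)(C(C)C)C(C)C)\[C@H]2[C@H]1C[C@]2(C)CO[Si](c3ccccc3)(c4ccccc4)C(C)(C)C | intermediate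
28 | allyl (1S,4E,9R,11S)-11-(hydroxymethyl)-4,11-dimethyl-8-methylidene-2-oxobicyclo[7.2.0]undec-4-ene-3-carboxylate (C3 undefined) | C=C1CC/C=C(C)/C(C(=O)OCC=C)C(=O)[C@H]2[C@H]1C[C@]2(C)CO | intermediate
29 | (1S,4E,9R,11S)-11-(hydroxymethyl)-4,11-dimethyl-8-methylidenebicyclo[7.2.0]undec-4-en-2-one | C=C1CC/C=C(C)/CC(=O)[C@H]2[C@H]1C[C@]2(C)CO | intermediate
30 | 4-methylbenzenesulfonylhydrazone of 29 | C=C1CC/C=C(C)/CC(=NNS(=O)(=O)c3ccc(C)cc3)[C@H]2[C@H]1C[C@]2(C)CO | intermediate (not isolated)
31 | [(1S,4E,9R,11S)-4,11-dimethyl-8-methylidenebicyclo[7.2.0]undec-4-en-11-yl]methanol | C=C1CC/C=C(C)/CC[C@H]2[C@H]1C[C@]2(C)CO | intermediate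
32 | (1S,4E,9R,11S)-4,11-dimethyl-8-methylidenebicyclo[7.2.0]undec-4-ene-11-carbaldehyde | C=C1CC/C=C(C)/CC[C@H]2[C@H]1C[C@]2(C)C=O | intermediate
33 | (S)-(2-methyloxiran-2-yl)methanol | OC[C@@]1(C)CO1 | starting material
34 | (R)-2-methyloxirane-2-carbaldehyde | O=C[C@@]1(C)CO1 | intermediate (not isolated)
35 | (S)-2-ethynyl-2-methyloxirane | C#C[C@@]1(C)CO1 | intermediate
36 | 1-[(1S,4E,9R,11S)-4,11-dimethyl-8-methylidenebicyclo[7.2.0]undec-4-en-11-yl]-3-[(2S)-2-methyloxiran-2-yl]prop-2-yn-1-ol (carbinol epimers) | C=C1CC/C=C(C)/CC[C@H]2[C@H]1C[C@]2(C)C(O)C#C[C@@]3(C)CO3 | intermediate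
37 | (2Z)-1-[(1S,4E,9R,11S)-4,11-dimethyl-8-methylidenebicyclo[7.2.0]undec-4-en-11-yl]-3-[(2S)-2-methyloxiran-2-yl]prop-2-en-1-ol (carbinol epimers) | C=C1CC/C=C(C)/CC[C@H]2[C@H]1C[C@]2(C)C(O)/C=C\[C@@]3(C)CO3 | intermediate
38 | (2Z)-1-[(1S,4E,9R,11S)-4,11-dimethyl-8-methylidenebicyclo[7.2.0]undec-4-en-11-yl]-3-[(2S)-2-methyloxiran-2-yl]prop-2-en-1-one | C=C1CC/C=C(C)/CC[C@H]2[C@H]1C[C@]2(C)C(=O)/C=C\[C@@]3(C)CO3 | intermediate
39 | (3S,6R)-3-[(1S,4E,9R,11S)-4,11-dimethyl-8-methylidenebicyclo[7.2.0]undec-4-en-11-yl]-6-(hydroxymethyl)-6-methyl-3,6-dihydro-1,2-dioxin-3-ol | C=C1CC/C=C(C)/CC[C@H]2[C@H]1C[C@]2(C)[C@]1(O)C=C[C@](C)(CO)OO1 | intermediate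
40 | [(3R,6S)-6-[(1S,4E,9R,11S)-4,11-dimethyl-8-methylidenebicyclo[7.2.0]undec-4-en-11-yl]-6-hydroxy-3-methyl-3,6-dihydro-1,2-dioxin-3-yl]methyl acetate | C=C1CC/C=C(C)/CC[C@H]2[C@H]1C[C@]2(C)[C@]1(O)C=C[C@](C)(COC(C)=O)OO1 | intermediate
41 | [(3R,6S)-6-[(1S,4S,5S,9R,11S)-4,5-epoxy-4,11-dimethyl-8-methylidenebicyclo[7.2.0]undecan-11-yl]-6-hydroxy-3-methyl-3,6-dihydro-1,2-dioxin-3-yl]methyl acetate (CNP0169860.2) | C=C1CC[C@@H]2O[C@@]2(C)CC[C@H]2[C@H]1C[C@]2(C)[C@]1(O)C=C[C@](C)(COC(C)=O)OO1 | target

## Step count and least certain steps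

Total: 28 steps. The longest linear sequence is 26 steps (1 to 41 through steps 1–14, 16–21 and 23–28); steps 15 and 22 are single-step side branches.

Step 17 (key step). The most likely failure is that the opening is slow or reversible at temperatures mild enough to preserve the product. Forcing it invites hydrogen shifts or E-to-Z isomerisation of the strained diene, or loss of the silyl group. The fallback replaces the neutral thermal opening by an oxy-anion-accelerated one. It sets out from 26, which is treated with anhydrous TBAF in THF at −78 °C. This frees the tertiary alkoxide of allyl 11-[(tert-butyldiphenylsilyloxy)methyl]-2-hydroxy-4,11-dimethyl-8-methylidenetricyclo[7.2.0.0(2,5)]undec-3-ene-3-carboxylate F1 (not isolated). The alkoxide should open well below 0 °C, again with oxygen outward, to the enolate of the β-keto ester. Protonation with AcOH at low temperature gives allyl (1S,4E,9R,11S)-11-[(tert-butyldiphenylsilyloxy)methyl]-4,11-dimethyl-8-methylidene-2-oxobicyclo[7.2.0]undec-4-ene-3-carboxylate F2. Buffered TBAF as in step 18 then removes the remaining silyl ether and returns to the route at 28.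

Step 7. The methylene to be palladated lies between the amide-bearing carbon and a quaternary carbon, so slow C–H cleavage, weak enantio-discrimination, a second vinylation and erosion of the amide α-centre are all possible. The fallback gives up catalytic asymmetric induction for a robust bidentate auxiliary and a resolution.
- From 7, aminolysis with 8-aminoquinoline and AlMe3 gives cis-3-(hydroxymethyl)-3-methyl-N-(quinolin-8-yl)cyclobutane-1-carboxamide F3.
- Silylation with TBDPSCl gives its silyl ether F4.
- Pd(OAc)2/AgOAc-mediated alkenylation with 11 gives the racemic all-cis styryl amide F5.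
- Boc2O/DMAP then LiOH/H2O2 gives racemic all-cis 3-[(tert-butyldiphenylsilyloxy)methyl]-3-methyl-2-[(E)-2-phenylvinyl]cyclobutane-1-carboxylic acid F6.
- F6 is resolved by crystallisation of a 1-phenylethylammonium salt to the (1R,2R,3S) enantiomer.
- Coupling with MeNHOMe·HCl (EDCI, HOBt, i-Pr2NEt) returns to the route at 14.

Step 13. Closing a trans-fused seven-membered ring with four sp2 carbons may lose to intermolecular metathesis, and ruthenium hydrides may move the skipped diene into conjugation. The fallback closes the ring by an intramolecular Hosomi–Sakurai conjugate allylation, which forms C6–C7 instead of C5=C6.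
- From 16, CH2=CHMgBr at −78 °C and then Me3SiCH2MgCl give 1-[(1R,2S,3S)-3-[(tert-butyldiphenylsilyloxy)methyl]-2-(1-hydroxyprop-2-en-1-yl)-3-methylcyclobutyl]-2-(trimethylsilyl)ethan-1-one F7.
- Takai–Lombardo methylenation gives the allylsilane alcohol F8.
- Dess–Martin oxidation gives the vinyl ketone allylsilane F9.
- TiCl4 in CH2Cl2 at −78 °C should close the ring to (1S,7R,9S)-9-[(tert-butyldiphenylsilyloxy)methyl]-9-methyl-6-methylidenebicyclo[5.2.0]nonan-2-one F10.
- Kinetic deprotonation (LDA, THF, −78 °C) and i-Pr3SiOTf return to the route at 22.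

Step 16. After the Michael stage the zwitterion may collapse by silyl transfer to an open-chain adduct instead of closing. The hindered enol ether may be slow towards a β-substituted alkynoate, and the strong Lewis acid may isomerise the methylidene. The fallback keeps the disconnection but uses a neutral enamine as donor, the classical enamine–alkynoate two-carbon ring enlargement.
- From 21, conjugate reduction with [(Ph3P)CuH]6 gives the ketone F10.
- Pyrrolidine with TiCl4 gives the less substituted enamine 1-[(1S,7R,9S)-9-[(tert-butyldiphenylsilyloxy)methyl]-9-methyl-6-methylidenebicyclo[5.2.0]non-2-en-2-yl]pyrrolidine F11.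
- Heating with 25 in MeCN should give, through an aminocyclobutene that opens in situ, the ring-expanded dienamine ester F12.
- Hydrolysis with aqueous AcOH/NaOAc gives the β-keto ester F2, and buffered TBAF returns to the route at 28.
- Epimerisation at C1 during enamine formation is the weak point of this variant.

Step 20. Hydride delivery to a hindered medium-ring C=N is disfavoured by transannular strain. If the diazene fragments through a radical, the cyclobutylcarbinyl radical can open the four-membered ring. The fallback is an anionic low-temperature Wolff–Kishner reduction that avoids both. From 29, 1,2-bis(tert-butyldimethylsilyl)hydrazine with catalytic Sc(OTf)3 gives the N-silyl hydrazone F13. KOtBu/t-BuOH in DMSO at 23–60 °C should give 31 directly. The temperature is kept as low as possible to avoid base-induced olefin migration.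

Step 26. The tertiary allylic epoxide may open through a cation, with erosion of configuration at C15. The acid/peroxide mixture may oxidise or cyclise the strained diene, the Z-enone may isomerise, and C12 may settle as a mixture. The fallback inverts the order of the two late oxidations so that the acid-sensitive diene no longer exists during peroxide formation. From 38, m-CPBA at −20 °C gives (2Z)-1-[(1S,4S,5S,9R,11S)-4,5-epoxy-4,11-dimethyl-8-methylidenebicyclo[7.2.0]undecan-11-yl]-3-[(2S)-2-methyloxiran-2-yl]prop-2-en-1-one F14. The same perhydrolysis/hemiketalisation then relies on the faster opening of the allylic 2,2-disubstituted epoxide and gives the deacetyl target F15. Ac2O/pyridine returns to the route at 41.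

## Further compounds

F1 | step 17 | allyl 11-[(tert-butyldiphenylsilyloxy)methyl]-2-hydroxy-4,11-dimethyl-8-methylidenetricyclo[7.2.0.0(2,5)]undec-3-ene-3-carboxylate (as alkoxide) | C=C1CC[C@@H]2C(C)=C(C(=O)OCC=C)[C@]2(O)[C@H]2[C@H]1C[C@]2(C)CO[Si](c3ccccc3)(c4ccccc4)C(C)(C)C
F2 | step 17 | allyl (1S,4E,9R,11S)-11-[(tert-butyldiphenylsilyloxy)methyl]-4,11-dimethyl-8-methylidene-2-oxobicyclo[7.2.0]undec-4-ene-3-carboxylate | C=C1CC/C=C(C)/C(C(=O)OCC=C)C(=O)[C@H]2[C@H]1C[C@]2(C)CO[Si](c3ccccc3)(c4ccccc4)C(C)(C)C
F3 | step 7 | cis-3-(hydroxymethyl)-3-methyl-N-(quinolin-8-yl)cyclobutane-1-carboxamide | C1[C@H](C(=O)Nc2cccc3cccnc23)C[C@]1(C)CO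
F4 | step 7 | cis-3-[(tert-butyldiphenylsilyloxy)methyl]-3-methyl-N-(quinolin-8-yl)cyclobutane-1-carboxamide | C1[C@H](C(=O)Nc2cccc3cccnc23)C[C@]1(C)CO[Si](c4ccccc4)(c5ccccc5)C(C)(C)C
F5 | step 7 | all-cis 3-[(tert-butyldiphenylsilyloxy)methyl]-3-methyl-2-[(E)-2-phenylvinyl]-N-(quinolin-8-yl)cyclobutane-1-carboxamide (racemate, one enantiomer drawn) | c6ccccc6/C=C/[C@@H]1[C@H](C(=O)Nc2cccc3cccnc23)C[C@]1(C)CO[Si](c4ccccc4)(c5ccccc5)C(C)(C)C
F6 | step 7 | all-cis 3-[(tert-butyldiphenylsilyloxy)methyl]-3-methyl-2-[(E)-2-phenylvinyl]cyclobutane-1-carboxylic acid (racemate; the drawn (1R,2R,3S) enantiomer is carried on after resolution) | c6ccccc6/C=C/[C@@H]1[C@H](C(=O)O)C[C@]1(C)CO[Si](c4ccccc4)(c5ccccc5)C(C)(C)C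
F7 | step 13 | 1-[(1R,2S,3S)-3-[(tert-butyldiphenylsilyloxy)methyl]-2-(1-hydroxyprop-2-en-1-yl)-3-methylcyclobutyl]-2-(trimethylsilyl)ethan-1-one | C=CC(O)[C@H]1[C@H](C(=O)C[Si](C)(C)C)C[C@]1(C)CO[Si](c3ccccc3)(c4ccccc4)C(C)(C)C
F8 | step 13 | 1-[(1S,2R,4S)-4-[(tert-butyldiphenylsilyloxy)methyl]-4-methyl-2-[3-(trimethylsilyl)prop-1-en-2-yl]cyclobutyl]prop-2-en-1-ol | C=CC(O)[C@H]1[C@H](C(=C)C[Si](C)(C)C)C[C@]1(C)CO[Si](c3ccccc3)(c4ccccc4)C(C)(C)C
F9 | step 13 | 1-[(1S,2R,4S)-4-[(tert-butyldiphenylsilyloxy)methyl]-4-methyl-2-[3-(trimethylsilyl)prop-1-en-2-yl]cyclobutyl]prop-2-en-1-one | C=CC(=O)[C@H]1[C@H](C(=C)C[Si](C)(C)C)C[C@]1(C)CO[Si](c3ccccc3)(c4ccccc4)C(C)(C)C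
F10 | step 13 | (1S,7R,9S)-9-[(tert-butyldiphenylsilyloxy)methyl]-9-methyl-6-methylidenebicyclo[5.2.0]nonan-2-one | C=C1CCCC(=O)[C@H]2[C@H]1C[C@]2(C)CO[Si](c3ccccc3)(c4ccccc4)C(C)(C)C
F11 | step 16 | 1-[(1S,7R,9S)-9-[(tert-butyldiphenylsilyloxy)methyl]-9-methyl-6-methylidenebicyclo[5.2.0]non-2-en-2-yl]pyrrolidine | C=C1CCC=C(N3CCCC3)[C@H]2[C@H]1C[C@]2(C)CO[Si](c4ccccc4)(c5ccccc5)C(C)(C)C
F12 | step 16 | allyl (1S,2Z,4E,9R,11S)-11-[(tert-butyldiphenylsilyloxy)methyl]-4,11-dimethyl-8-methylidene-2-(pyrrolidin-1-yl)bicyclo[7.2.0]undeca-2,4-diene-3-carboxylate | C=C1CC/C=C(C)/C(C(=O)OCC=C)=C(N3CCCC3)\[C@H]2[C@H]1C[C@]2(C)CO[Si](c4ccccc4)(c5ccccc5)C(C)(C)C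
F13 | step 20 | N-(tert-butyldimethylsilyl)hydrazone of 29 | C=C1CC/C=C(C)/CC(=NN[Si](C)(C)C(C)(C)C)[C@H]2[C@H]1C[C@]2(C)CO
F14 | step 26 | (2Z)-1-[(1S,4S,5S,9R,11S)-4,5-epoxy-4,11-dimethyl-8-methylidenebicyclo[7.2.0]undecan-11-yl]-3-[(2S)-2-methyloxiran-2-yl]prop-2-en-1-one | C=C1CC[C@@H]2O[C@@]2(C)CC[C@H]2[C@H]1C[C@]2(C)C(=O)/C=C\[C@@]3(C)CO3
F15 | step 26 | (3S,6R)-3-[(1S,4S,5S,9R,11S)-4,5-epoxy-4,11-dimethyl-8-methylidenebicyclo[7.2.0]undecan-11-yl]-6-(hydroxymethyl)-6-methyl-3,6-dihydro-1,2-dioxin-3-ol | C=C1CC[C@@H]2O[C@@]2(C)CC[C@H]2[C@H]1C[C@]2(C)[C@]1(O)C=C[C@](C)(CO)OO1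
A1 | alternative 1 | (3R,4R)-3-[2-(tert-butyldimethylsilyloxy)ethyl]-2-diazo-4-ethenyl-4-methylcyclopentan-1-one | O=C1C[C@](C)(C=C)[C@@H](CCO[Si](C)(C)C(C)(C)C)C1=[N+]=[N-]
A2 | alternative 1 | methyl 2-[2-(tert-butyldimethylsilyloxy)ethyl]-3-ethenyl-3-methylcyclobutane-1-carboxylate (ester trans to the chain) | COC(=O)[C@@H]1C[C@](C)(C=C)[C@H]1CCO[Si](C)(C)C(C)(C)C
A3 | alternative 2 | (2Z)-1-[(1S,4E,9R,11S)-4,11-dimethyl-8-methylidenebicyclo[7.2.0]undec-4-en-11-yl]-3-[(2S)-2-methyloxiran-2-yl]prop-2-en-1-one (identical with 38) | C=C1CC/C=C(C)/CC[C@H]2[C@H]1C[C@]2(C)C(=O)/C=C\[C@@]3(C)CO3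
A4 | alternative 2 | (3S,6R)-3-[(1S,4E,9R,11S)-4,11-dimethyl-8-methylidenebicyclo[7.2.0]undec-4-en-11-yl]-6-(hydroxymethyl)-6-methyl-3,6-dihydro-1,2-dioxin-3-ol (identical with 39) | C=C1CC/C=C(C)/CC[C@H]2[C@H]1C[C@]2(C)[C@]1(O)C=C[C@](C)(CO)OO1
A5 | alternative 3 | (2E,6E,10E)-12-(tert-butyldiphenylsilyloxy)-3,7,11-trimethyldodeca-2,6,10-trien-1-yl acetate | CC(=O)OC/C=C(C)/CC/C=C(C)/CC/C=C(C)/CO[Si](c1ccccc1)(c1ccccc1)C(C)(C)C
A6 | alternative 3 | tert-butyl{[(1S,4E,9R,11S)-4,11-dimethyl-8-methylidenebicyclo[7.2.0]undec-4-en-11-yl]methoxy}diphenylsilane | C=C1CC/C=C(C)/CC[C@H]2[C@H]1C[C@]2(C)CO[Si](c3ccccc3)(c4ccccc4)C(C)(C)C
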